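**Retrosynthetic overview**
1. Target 29 ⇐ its 8-O-triethylsilyl ether 28 ⇐ macrocyclic alkenylboronate/allylic chloride 26 + CO2. One operation makes C15–C16 and O–C2 and closes the γ-lactone (ring B) last.
2. Enabling feature: vinylic C15 and allylic C2 (activated by C3=C4) sit 1,3 to each other across C1 on the rim of the 14-membered carbocycle (ring A). O=C=O therefore fits between them as the C16–O edge of a five-membered ring, and the C18 methyl, cis to C2, shuts off attack at C4.
3. 26 ⇐ 25 ⇐ 24: ring A by ring-closing metathesis at C6=C7, then OH → Cl with inversion at C2.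
4. 24 ⇐ allene 17 + enal 22 + B2pin2: a copper-catalysed borylative coupling makes C1–C2, sets C1 and C2, and puts boron on C15.
5. 17 ⇐ geraniol: (S)-linalool supplies C8, Z-olefination and Sharpless epoxidation give the cis-oxirane (ring C, C11/C12), and propargylation sets C13. Ring order: C → A → B.

Key step: step 17

Numbering (cembrane): C1 (ring-fusion CH bearing C15), C2 (lactone O–CH), C3=C4(C18), C5, C6=C7, C8(C19, OH), C9, C10, C11–C12(C20) oxirane, C13 (OAc), C14; C15(=C17H2)–C16(=O)O. The target is 1S,2S,3E,6E,8S,11S,12S,13R, with H1/H2 cis, C10 and C13 cis on the oxirane, and C13–O erythro to the oxirane oxygen.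

Remark on the chemistry: the catalyst antipodes named in steps 9 and 14 are those expected from the accepted closed transition-state models. Both antipodes of each are commercial, so the sense of induction can be matched to the substrate.

**Step 1**
Reactants: 1 geraniol
Product: 2 (2S,3S)-2,3-epoxygeraniol
Conditions: Ti(OiPr)4 (5 mol %), L-(+)-diethyl tartrate (6 mol %), t-BuOOH, 4 Å MS, CH2Cl2, −20 °C
Reagents that add atoms: tert-butyl hydroperoxide, CC(C)(C)OO
Why: Sharpless asymmetric epoxidation, in which the titanium L-(+)-tartrate complex binds the allylic alcohol and delivers oxygen to one face of the C2=C3 bond only, sets the tertiary C–O centre that becomes C8 (S) and leaves the undirected distal olefin alone.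

**Step 2**
Reactants: 2 (2S,3S)-2,3-epoxygeraniol
Product: 4 (S)-linalool, via epoxy iodide 3 (not isolated)
Conditions: I2, PPh3, imidazole, THF, 0 °C; then Zn, AcOH, EtOH, rt
Reagents that add atoms: none
Why: Appel-type iodination followed by zinc insertion and β-alkoxide elimination (reductive epoxide opening) breaks only the secondary C–O bond, so the tertiary carbinol centre passes unchanged into (S)-linalool while the vinyl group needed for ring closure is created.

**Step 3**
Reactants: 4 (S)-linalool
Product: 5 (S)-linalool triethylsilyl ether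
Conditions: Et3SiOTf, 2,6-lutidine, CH2Cl2, −78 → 0 °C
Reagents that add atoms: triethylsilyl triflate, CC[Si](CC)(CC)OS(=O)(=O)C(F)(F)F
Why: Silylation of the hindered tertiary alcohol by the highly electrophilic silyl triflate masks the hydroxyl, which would otherwise form a lactol with the aldehyde of step 4 and add to the enoate of step 5.

**Step 4**
Reactants: 5 (S)-linalool triethylsilyl ether
Product: 6 (S)-4-methyl-4-(triethylsilyloxy)hex-5-enal
Conditions: O3 (1 equiv, Sudan Red 7B end point), CH2Cl2–MeOH, −78 °C; then Me2S
Reagents that add atoms: ozone, [O-][O+]=O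
Why: Chemoselective ozonolysis works because the electron-rich trisubstituted olefin reacts much faster than the monosubstituted vinyl group shielded by the quaternary silyloxy carbon, and the dye marks the end point before the second olefin is touched.

**Step 5**
Reactants: 6 (S)-4-methyl-4-(triethylsilyloxy)hex-5-enal; 7 ethyl 2-[bis(2,2,2-trifluoroethoxy)phosphoryl]propanoate
Product: 8 ethyl (2Z,6S)-2,6-dimethyl-6-(triethylsilyloxy)octa-2,7-dienoate
Conditions: KN(SiMe3)2, 18-crown-6, THF, −78 °C
Reagents that add atoms: none
Why: The Still–Gennari modification of the Horner–Wadsworth–Emmons reaction, whose electron-poor phosphonate makes elimination from the kinetic adduct fast, should give the Z-trisubstituted enoate that places C10 and C13 cis as the cis-oxirane demands.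

**Step 6**
Reactants: 8 Z-enoate
Product: 9 (2Z,6S)-2,6-dimethyl-6-(triethylsilyloxy)octa-2,7-dien-1-ol
Conditions: iBu2AlH (2.5 equiv), CH2Cl2, −78 °C; Rochelle salt work-up
Reagents that add atoms: none
Why: 1,2-Reduction of the enoate by iBu2AlH at low temperature gives the allylic alcohol without touching the olefin geometry or the silyl ether.

**Step 7**
Reactants: 9 Z-allylic alcohol
Product: 10 cis-epoxy alcohol, {(2R,3S)-2-methyl-3-[(3S)-3-methyl-3-(triethylsilyloxy)pent-4-enyl]oxiran-2-yl}methanol
Conditions: Ti(OiPr)4, D-(−)-diethyl tartrate, t-BuOOH, 4 Å MS, CH2Cl2, −20 °C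
Reagents that add atoms: tert-butyl hydroperoxide, CC(C)(C)OO
Why: Sharpless asymmetric epoxidation under reagent control, here with the D-(−)-tartrate, adds oxygen stereospecifically to the Z-olefin and so sets C11 and C12 together as the cis-oxirane of the target, while the vinyl group, which is not a free allylic alcohol, is not epoxidised.

**Step 8**
Reactants: 10 cis-epoxy alcohol
Product: 11 epoxy aldehyde, (2S,3S)-2-methyl-3-[(3S)-3-methyl-3-(triethylsilyloxy)pent-4-enyl]oxirane-2-carbaldehyde
Conditions: TEMPO (10 mol %), PhI(OAc)2, CH2Cl2, rt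
Reagents that add atoms: none
Why: Oxoammonium (TEMPO) oxidation stops at the aldehyde under nearly neutral conditions, the oxirane survives, and the fully substituted C12 cannot epimerise.

**Step 9**
Reactants: 11 epoxy aldehyde; 12 allenylboronic acid pinacol ester
Product: 14 (13R)-homopropargylic alcohol, via borate ester 13 (not isolated)
Conditions: (R)-TRIP (10 mol %), 4 Å MS, toluene, −20 °C; aqueous work-up
Reagents that add atoms: none
Why: Chiral-phosphoric-acid-catalysed propargylation with an allenylboronate runs through a closed six-membered SE2' transition state in which the (R)-catalyst should expose the Re face of the aldehyde, a sense that the dipole-opposed conformer of the α-oxygenated aldehyde (attack past the C20 methyl) should reinforce, and this sets C13 (R) erythro to the oxirane.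

**Step 10**
Reactants: 14 (13R)-homopropargylic alcohol
Product: 15 (13R)-homopropargylic acetate
Conditions: Ac2O, pyridine, DMAP (cat.), CH2Cl2, rt
Reagents that add atoms: acetic anhydride, CC(=O)OC(C)=O
Why: DMAP-catalysed acylation installs the C13 acetate of the target at once, so that it serves as its own protecting group through the remaining steps, none of which uses a hydride or a strong free nucleophile.

**Step 11**
Reactants: 15 (13R)-homopropargylic acetate
Product: 17 terminal allene (C14–C1H=C15=C17H2), via propargylic amine 16 (not isolated)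
Conditions: (CH2O)n, CuI (0.5 equiv), Cy2NH, 1,4-dioxane, reflux
Reagents that add atoms: paraformaldehyde (as formaldehyde), C=O
Why: Crabbé homologation, that is copper-mediated Mannich coupling to propargylic amine 16 followed by 1,5-hydride transfer and loss of the imine, adds C17 and turns the terminal alkyne into the monosubstituted allene under conditions that esters, oxiranes and silyl ethers tolerate.

**Step 12**
Reactants: 18 pent-1-en-4-yne
Product: 21 (E)-3-methylhexa-2,5-dien-1-ol, via alkenylalane 19 (not isolated), via lithium alanate 20 (not isolated)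
Conditions: Me3Al, Cp2ZrCl2 (20 mol %), ClCH2CH2Cl, 0 °C → rt; then n-BuLi, THF–hexane, −78 °C; (CH2O)n, → rt
Reagents that add atoms: trimethylaluminium, C[Al](C)C; paraformaldehyde (as formaldehyde), C=O
Why: Negishi zirconium-catalysed carboalumination adds methyl and aluminium syn across the alkyne (methyl to the internal carbon, the isolated olefin being far less reactive), and the derived alanate is hydroxymethylated with retention, which fixes the E-geometry of C3=C4.

**Step 13**
Reactants: 21 (E)-3-methylhexa-2,5-dien-1-ol
Product: 22 (E)-3-methylhexa-2,5-dienal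
Conditions: MnO2, CH2Cl2, rt
Reagents that add atoms: none
Why: MnO2 oxidises the allylic alcohol selectively under neutral heterogeneous conditions, so neither the E-geometry nor the skipped diene is disturbed.

**Step 14**
Reactants: 17 terminal allene; 22 (E)-3-methylhexa-2,5-dienal
Product: 24 acyclic 1,2-syn (1S,2R)-alcohol bearing C15–Bpin, via O-boryl adduct 23 (not isolated)
Conditions: B2pin2, CuCl (5 mol %), (R)-DTBM-SEGPHOS (5.5 mol %), NaOtBu (20 mol %), THF, rt; aqueous NH4Cl work-up
Reagents that add atoms: bis(pinacolato)diboron, CC1(C)OB(OC1(C)C)B1OC(C)(C)C(C)(C)O1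
Why: In this copper-catalysed borylative allene–aldehyde coupling the Cu–Bpin species adds across the terminal C15=C17 bond anti to the C14 substituent with boron on the central carbon, the resulting (Z)-2-boryl-allylcopper attacks the enal 1,2 through its γ-carbon C1 in a closed chair transition state that gives the 1,2-syn relationship, and the chiral bisphosphine selects the aldehyde face and thereby the absolute configuration.

**Step 15**
Reactants: 24 acyclic 1,2-syn alcohol
Product: 25 macrocyclic (2R)-alcohol (ring A, 6E)
Conditions: second-generation Hoveyda–Grubbs catalyst (10 mol %), 1,4-benzoquinone (20 mol %), toluene (1 mM), 80 °C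
Reagents that add atoms: none
Why: In this ring-closing metathesis the catalyst loads on the unhindered allyl terminus (C6) and closes onto the C7 vinyl group, the quaternary C8 makes the Z-olefin prohibitively strained so the E-olefin should result, and the C15 borylalkene is out of reach because it could only give a seven-membered ring containing the E-C3=C4 bond.

**Step 16**
Reactants: 25 macrocyclic (2R)-alcohol
Product: 26 macrocyclic (2S)-allylic chloride (1,2-anti)
Conditions: PPh3, Cl3CC(O)CCl3, 2,6-lutidine, CH2Cl2, −30 → 0 °C
Reagents that add atoms: hexachloroacetone, ClC(Cl)(Cl)C(=O)C(Cl)(Cl)Cl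
Why: In this Appel-type chlorination the alkoxyphosphonium ion formed under neutral conditions is displaced by chloride in an SN2 process with inversion at C2, attack at the tertiary C4 terminus being sterically disfavoured, which removes a hydroxyl that would quench the alkenylcopper of step 17 and turns it into the nucleofuge placed for a second inversion.

**Step 17**
Reactants: 26 macrocyclic (2S)-allylic chloride
Product: 28 8-O-triethylsilyl ether of the target (ring B closed), via potassium carboxylate 27 (not isolated)
Conditions: CO2 (1 atm), (IPr)CuCl (10 mol %; IPr = 1,3-bis(2,6-diisopropylphenyl)imidazol-2-ylidene), KOtBu (1.1 equiv, slow addition), THF, 23 → 50 °C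
Reagents that add atoms: carbon dioxide, O=C=O
Why: Proposed new method: (IPr)CuOtBu, formed from (IPr)CuCl and KOtBu, transmetalates with the C15–B bond of 26, the alkenylcopper inserts CO2 to make C15–C16, and carboxylate 27 then displaces the allylic C2 chloride from the rear to make O–C2, so both lactone oxygens and C16 come from one CO2 molecule. The closest known reaction types are the carbene–copper-catalysed carboxylation of alkenylboronic esters with CO2 and the monovalent-copper-catalysed carboxylative coupling of terminal alkynes, CO2 and allylic chlorides to allylic esters, and what is new is their intramolecular merger on an alkenylboronate. Ring B is the only ring closed and it closes in the 5-exo-tet mode. C2 is the only stereocentre touched and is set by stereospecific inversion of the (2S)-chloride, which places H1 and H2 cis, while C1 is a spectator because no enolisable intermediate arises next to it. The step needs CO2 insertion to outrun C–C coupling of the alkenylcopper with the allylic chloride and needs oxygen to attack C2 rather than C4: α-coupling would give a methylenecyclopropane, γ-coupling or O-attack at C4 requires the rotamer with C1 in the olefin plane next to the C18 methyl (severe A1,3 strain), and O-attack at C4 would also build a seven-membered lactone at a tertiary carbon. Slow addition of KOtBu under CO2 keeps free alkoxide low, which protects the C13 acetate and suppresses E2 loss of HCl.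

**Step 18**
Reactants: 28 8-O-triethylsilyl ether of the target
Product: 29 target CNP0288879.2
Conditions: HF·pyridine, pyridine, THF, 0 °C → rt
Reagents that add atoms: none
Why: Fluoride-driven cleavage of the Si–O bond with pyridine-buffered HF removes the tertiary triethylsilyl ether without opening the oxirane, hydrolysing the acetate or adding to the α-methylene lactone.

**Compound list**
1 | geraniol, (E)-3,7-dimethylocta-2,6-dien-1-ol | CC(C)=CCC/C(C)=C/CO | starting material
2 | (2S,3S)-2,3-epoxygeraniol | CC(C)=CCC[C@]1(C)O[C@H]1CO | intermediate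
3 | 2,3-epoxygeranyl iodide (oxirane as in 2) | CC(C)=CCC[C@]1(C)O[C@H]1CI | intermediate
4 | (S)-linalool | CC(C)=CCC[C@](C)(O)C=C | intermediate
5 | (S)-linalool triethylsilyl ether | CC(C)=CCC[C@](C)(O[Si](CC)(CC)CC)C=C | intermediate
6 | (S)-4-methyl-4-(triethylsilyloxy)hex-5-enal | O=CCC[C@](C)(O[Si](CC)(CC)CC)C=C | intermediate
7 | ethyl 2-[bis(2,2,2-trifluoroethoxy)phosphoryl]propanoate | CCOC(=O)C(C)P(=O)(OCC(F)(F)F)OCC(F)(F)F | starting material
8 | ethyl (2Z,6S)-2,6-dimethyl-6-(triethylsilyloxy)octa-2,7-dienoate | CCOC(=O)/C(C)=C\CC[C@](C)(O[Si](CC)(CC)CC)C=C | intermediate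
9 | (2Z,6S)-2,6-dimethyl-6-(triethylsilyloxy)octa-2,7-dien-1-ol | OC/C(C)=C\CC[C@](C)(O[Si](CC)(CC)CC)C=C | intermediate
10 | {(2R,3S)-2-methyl-3-[(3S)-3-methyl-3-(triethylsilyloxy)pent-4-enyl]oxiran-2-yl}methanol (cis-oxirane) | OC[C@@]1(C)O[C@H]1CC[C@](C)(O[Si](CC)(CC)CC)C=C | intermediate
11 | (2S,3S)-2-methyl-3-[(3S)-3-methyl-3-(triethylsilyloxy)pent-4-enyl]oxirane-2-carbaldehyde | O=C[C@@]1(C)O[C@H]1CC[C@](C)(O[Si](CC)(CC)CC)C=C | intermediate
12 | allenylboronic acid pinacol ester | C=C=CB1OC(C)(C)C(C)(C)O1 | starting material
13 | pinacol borate ester of 14 | C#CC[C@@H](OB1OC(C)(C)C(C)(C)O1)[C@@]2(C)O[C@H]2CC[C@](C)(O[Si](CC)(CC)CC)C=C | intermediate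
14 | (1R)-1-{(2R,3S)-2-methyl-3-[(3S)-3-methyl-3-(triethylsilyloxy)pent-4-enyl]oxiran-2-yl}but-3-yn-1-ol (13R, erythro) | C#CC[C@@H](O)[C@@]1(C)O[C@H]1CC[C@](C)(O[Si](CC)(CC)CC)C=C | intermediate
15 | acetate of 14 | C#CC[C@@H](OC(C)=O)[C@@]1(C)O[C@H]1CC[C@](C)(O[Si](CC)(CC)CC)C=C | intermediate
16 | N,N-dicyclohexyl propargylic amine (Mannich base of 15) | C1CCC(CC1)N(CC#CC[C@@H](OC(C)=O)[C@@]2(C)O[C@H]2CC[C@](C)(O[Si](CC)(CC)CC)C=C)C3CCCCC3 | intermediate
17 | terminal allene, penta-3,4-dienyl homologue of 15 (8S,11S,12S,13R) | C=C=CC[C@@H](OC(C)=O)[C@@]1(C)O[C@H]1CC[C@](C)(O[Si](CC)(CC)CC)C=C | intermediate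
18 | pent-1-en-4-yne | C=CCC#C | starting material
19 | (E)-dimethyl(2-methylpenta-1,4-dienyl)alane | C=CC/C(C)=C/[Al](C)C | intermediate
20 | lithium butyl(dimethyl)[(E)-2-methylpenta-1,4-dienyl]alanate | [Li+].C=CC/C(C)=C/[Al-](C)(C)CCCC | intermediate
21 | (E)-3-methylhexa-2,5-dien-1-ol | C=CC/C(C)=C/CO | intermediate
22 | (E)-3-methylhexa-2,5-dienal | C=CC/C(C)=C/C=O | intermediate
23 | O-Bpin ether of 24 | C=CC/C(C)=C/[C@H](OB1OC(C)(C)C(C)(C)O1)[C@H](C(=C)B2OC(C)(C)C(C)(C)O2)C[C@@H](OC(C)=O)[C@@]3(C)O[C@H]3CC[C@](C)(O[Si](CC)(CC)CC)C=C | intermediate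
24 | acyclic 1,2-syn (1S,2R)-alcohol with C15–Bpin (3E,8S,11S,12S,13R) | C=CC/C(C)=C/[C@H](O)[C@H](C(=C)B1OC(C)(C)C(C)(C)O1)C[C@@H](OC(C)=O)[C@@]2(C)O[C@H]2CC[C@](C)(O[Si](CC)(CC)CC)C=C | intermediate
25 | macrocyclic (1S,2R,3E,6E)-alcohol with C15–Bpin | O[C@H]1/C=C(\C)C/C=C/[C@@](C)(O[Si](CC)(CC)CC)CC[C@@H]2O[C@]2(C)[C@H](OC(C)=O)C[C@H]1C(=C)B3OC(C)(C)C(C)(C)O3 | intermediate
26 | macrocyclic (1S,2S)-allylic chloride with C15–Bpin (C2 inverted) | Cl[C@@H]1/C=C(\C)C/C=C/[C@@](C)(O[Si](CC)(CC)CC)CC[C@@H]2O[C@]2(C)[C@H](OC(C)=O)C[C@H]1C(=C)B3OC(C)(C)C(C)(C)O3 | intermediate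
27 | potassium acrylate derived from 26 (C15–CO2K, C2–Cl) | Cl[C@@H]1/C=C(\C)C/C=C/[C@@](C)(O[Si](CC)(CC)CC)CC[C@@H]2O[C@]2(C)[C@H](OC(C)=O)C[C@H]1C(=C)C(=O)[O-].[K+] | intermediate
28 | 8-O-triethylsilyl ether of the target (cis-fused α-methylene-γ-lactone) | C=C1C(=O)O[C@H]2/C=C(\C)C/C=C/[C@@](C)(O[Si](CC)(CC)CC)CC[C@@H]3O[C@]3(C)[C@H](OC(C)=O)C[C@@H]12 | intermediate
29 | CNP0288879.2, (1S,2S,3E,6E,8S,11S,12S,13R)-13-acetoxy-11,12-epoxy-8-hydroxycembra-3,6,15(17)-trien-16,2-olide | C=C1C(=O)O[C@H]2/C=C(\C)C/C=C/[C@@](C)(O)CC[C@@H]3O[C@]3(C)[C@H](OC(C)=O)C[C@@H]12 | target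

**Step count**
Total step count: 18.
Longest linear sequence: 16 (steps 1–11 and 14–18).

**Steps most likely to fail**

*Step 17.* The alkenylcopper may couple directly with the allylic chloride or be protonated before CO2 inserts. The chloride may also ionise before the carboxylate arrives, which would erode the configuration at C2. The fallback splits the two bond formations into individually known reactions; it sets out from 25 and comes back at 28.
- Acylation of 25 with methyl chloroformate and pyridine gives the allylic methyl carbonate F1 with the C2–O bond untouched.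
- Copper-catalysed carboxylation of the alkenylboronate under fluoride activation ((IPr)CuCl, CsF, CO2, DMF) and mild acidification gives the acrylic acid F2.
- Pd(PPh3)4 in THF then ionises the carbonate with inversion. The tethered carboxylate attacks C2 of the allylpalladium unit on the face away from the metal, so double inversion gives the cis-fused lactone 28.

*Step 16.* Activation of the γ,γ-disubstituted allylic alcohol may be accompanied by ionisation or allylic transposition, with loss of stereochemical fidelity at C2, or by attack of the chlorophosphonium species on the oxirane. The fallback inverts C2 by redox chemistry instead of substitution and then activates oxygen with retention; it sets out from 25 and comes back at 28.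
- Dess–Martin oxidation gives the enone F3.
- Corey–Bakshi–Shibata reduction with catecholborane gives the (2S)-epimeric alcohol F4 under reagent control.
- ClP(O)(OEt)2 with DMAP gives the diethyl phosphate F5. It carries its nucleofuge in the same 1,2-anti arrangement as 26 and is submitted to the conditions of step 17 to give 28.

*Step 15.* The vinyl group next to the quaternary silyloxy carbon may engage too slowly, so that oligomerisation through the allyl terminus or migration of the skipped diene takes over. The fallback changes the ring order to C → B → A; it sets out from 24 and comes back at 29.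
- Appel-type chlorination of 24 gives the acyclic allylic chloride F6.
- Carboxylative lactonisation as in step 17 gives the acyclic α-methylene lactone F7.
- Buffered HF·pyridine gives the free tertiary allylic alcohol F8.
- Ring-closing metathesis is run last. The free allylic hydroxyl should speed up engagement of the C7 vinyl group, and the α-methylene group stays out of reach for the same geometric reason as in step 15. This gives 29 directly.

**Further compounds**
F1 | step 17 | allylic methyl carbonate of 25 | COC(=O)O[C@H]1/C=C(\C)C/C=C/[C@@](C)(O[Si](CC)(CC)CC)CC[C@@H]2O[C@]2(C)[C@H](OC(C)=O)C[C@H]1C(=C)B3OC(C)(C)C(C)(C)O3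
F2 | step 17 | acrylic acid bearing the C2 methyl carbonate | COC(=O)O[C@H]1/C=C(\C)C/C=C/[C@@](C)(O[Si](CC)(CC)CC)CC[C@@H]2O[C@]2(C)[C@H](OC(C)=O)C[C@H]1C(=C)C(=O)O
F3 | step 16 | macrocyclic C2 enone | O=C1/C=C(\C)C/C=C/[C@@](C)(O[Si](CC)(CC)CC)CC[C@@H]2O[C@]2(C)[C@H](OC(C)=O)C[C@H]1C(=C)B3OC(C)(C)C(C)(C)O3
F4 | step 16 | macrocyclic (2S)-epimeric alcohol | O[C@@H]1/C=C(\C)C/C=C/[C@@](C)(O[Si](CC)(CC)CC)CC[C@@H]2O[C@]2(C)[C@H](OC(C)=O)C[C@H]1C(=C)B3OC(C)(C)C(C)(C)O3
F5 | step 16 | diethyl phosphate of F4 | CCOP(=O)(OCC)O[C@@H]1/C=C(\C)C/C=C/[C@@](C)(O[Si](CC)(CC)CC)CC[C@@H]2O[C@]2(C)[C@H](OC(C)=O)C[C@H]1C(=C)B3OC(C)(C)C(C)(C)O3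
F6 | step 15 | acyclic allylic chloride (C2 inverted) | C=CC/C(C)=C/[C@@H](Cl)[C@H](C(=C)B1OC(C)(C)C(C)(C)O1)C[C@@H](OC(C)=O)[C@@]2(C)O[C@H]2CC[C@](C)(O[Si](CC)(CC)CC)C=C
F7 | step 15 | acyclic cis-α-methylene-γ-lactone, 8-O-triethylsilyl ether | C=C1C(=O)O[C@@H](/C=C(\C)CC=C)[C@H]1C[C@@H](OC(C)=O)[C@@]2(C)O[C@H]2CC[C@](C)(O[Si](CC)(CC)CC)C=C
F8 | step 15 | acyclic cis-α-methylene-γ-lactone with free C8 hydroxyl | C=C1C(=O)O[C@@H](/C=C(\C)CC=C)[C@H]1C[C@@H](OC(C)=O)[C@@]2(C)O[C@H]2CC[C@](C)(O)C=C
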